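**Retrosynthetic overview**
1. Side chain last: the (11E)-alkene comes from a Julia–Kocienski olefination of the C11 sulfone 17 with the α-alkoxy aldehyde 21; its C13 centre is set by a palladium-catalysed dynamic kinetic asymmetric addition of 4-methoxybenzyl alcohol to isoprene monoepoxide.
2. Ring B adjustments: the C17 oxygen by SeO2 oxidation of the C8 methyl group, C9/C11 by methylenation of the C9 ketone and face-selective hydroboration, the axial C6 oxygen by Luche reduction of a 6-ketone.
3. Key disconnection C1–C10: ring A is closed onto the intact aromatic ring B of phenol 6 by an enantioselective dearomative C-alkylation. Order of ring formation: ring B (bought as 2,6-dimethylphenol), then ring A (step 3).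
4. Enabling feature: in 6 the six ring B carbons (C5–C10) form a phenoxide with its oxygen on C9, so the methyl-bearing ortho carbon C10 is nucleophilic; the four-atom bromoalkyl tether on the neighbouring carbon C5 can reach only C10; the para-methoxy group on C6 stores the 6-ketone.
5. Phenol 6 from 2,6-dimethylphenol: oxidation to quinone monoketal 3, iron-hydride radical conjugate addition of 5-bromo-2-methylpent-2-ene (C4–C5 bond, gem-dimethyl carbon), then loss of methanol.

Key step: step 3

Remark on numbering: locants follow labdane numbering (decalin C1–C10, C11 on C9, C17 on C8, C18/C19 on C4, C20 on C10); "12,13,14,15,16-pentanorlabdane" is the C1–C11, C17–C20 skeleton.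
Assumption: the sense of induction of the chiral catalysts in steps 3 and 12 is taken as written; if either gives the mirror-image product, its commercial (pseudo)enantiomer is used instead.

**Route**

Step 1
Reactants: 1 2,6-dimethylphenol
Product: 3 4,4-dimethoxy-2,6-dimethylcyclohexa-2,5-dien-1-one, via 4-methoxy-2,6-dimethylphenol 2 (not isolated)
Conditions: PhI(OAc)2 (2.2 equiv), MeOH, 0 °C → rt
Reagents that add atoms: methanol, CO
Why: Hypervalent-iodine oxidative dearomatisation: two successive two-electron oxidations, each with attack of methanol at the free para carbon, should give the p-quinone monoketal, and the two ortho methyl groups block attack at the ortho positions.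

Step 2
Reactants: 3 4,4-dimethoxy-2,6-dimethylcyclohexa-2,5-dien-1-one; 4 5-bromo-2-methylpent-2-ene
Product: 6 3-(5-bromo-2-methylpentan-2-yl)-4-methoxy-2,6-dimethylphenol, via radical conjugate adduct 5 (not isolated)
Conditions: Fe(acac)3 (30 mol%), PhSiH3, EtOH, 60 °C; then TsOH·H2O (cat.), rt
Reagents that add atoms: none
Why: Iron-hydride hydrogen atom transfer to the trisubstituted alkene gives the tertiary radical, which adds (Giese-type radical conjugate addition) to an unsubstituted β-carbon of the symmetric dienone, and acid then removes methanol across C5–C6 so that the ring aromatises with the methoxy group para and the new tert-alkyl group meta to the hydroxyl, without any regiochemical choice.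

Step 3
Reactants: 6 3-(5-bromo-2-methylpentan-2-yl)-4-methoxy-2,6-dimethylphenol
Product: 7 (8aR)-4-methoxy-2,5,5,8a-tetramethyl-6,7,8,8a-tetrahydronaphthalen-1(5H)-one
Conditions: O-allyl-N-(9-anthracenylmethyl)cinchonidinium bromide (10 mol%), CsOH·H2O, toluene (0.01 M), −20 °C → 0 °C
Reagents that add atoms: none
Why: Proposed new method: the caesium phenoxide of 6 is carried into toluene as a tight ion pair with the chiral ammonium cation, and its methyl-bearing ortho carbon C10 attacks the primary bromide carbon C1 intramolecularly (SN2), which breaks the aromaticity and gives a 6,6-disubstituted cyclohexa-2,4-dienone; the closest known reactions are the ortho C-alkylation of 2,6-dimethylphenoxides to 6-alkyl-6-methylcyclohexa-2,4-dienones in non-polar media, intramolecular phenolate C-alkylations that give fused and spiro dienones, and chiral phase-transfer alkylations that build quaternary carbons from indanone and β-keto ester enolates and from acylphloroglucinols. Ring A closes in a 6-exo-tet mode through a chair-like transition state in which the gem-dimethyl group (Thorpe–Ingold effect) holds the chain over the ring face. The only new stereocentre, C10, is controlled by the catalyst: the cation bound at the C9 oxygen shields one face of the planar phenoxide, so the tether must fold over the other face. The step needs C- over O-alkylation and one ring carbon out of several, and the substrate secures both: O-alkylation would need an eight-membered ring, the para carbon C6 and the other ortho carbon C8 are out of reach of the tether on C5, and the para-methoxy group raises the nucleophilicity at carbon. The product cannot rearomatise because C10 is quaternary, and the enol ether at C6 keeps the later 6-ketone masked and distinct from the C9 ketone.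

Step 4
Reactants: 7 (8aR)-4-methoxy-2,5,5,8a-tetramethyl-6,7,8,8a-tetrahydronaphthalen-1(5H)-one
Product: 9 (5R,10R)-12,13,14,15,16-pentanorlabda-7,9(11)-dien-6-one, via trienol methyl ether 8 (not isolated)
Conditions: Cp2TiMe2, toluene, 70 °C; then oxalic acid, THF–H2O, rt
Reagents that add atoms: dimethyltitanocene, C[Ti](C)(C1C=CC=C1)C1C=CC=C1 (the CH2 group); water, O (the ketone oxygen)
Why: Petasis methylenation (titanium carbenoid, suited to a hindered ketone that cannot enolise towards C10) of the only carbonyl group, then hydrolysis of the enol ether, in which C5 is protonated opposite the angular methyl group and can equilibrate through the C6 enol, should give the trans-fused ketone.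

Step 5
Reactants: 9 (5R,10R)-12,13,14,15,16-pentanorlabda-7,9(11)-dien-6-one
Product: 10 (5R,6S,10R)-12,13,14,15,16-pentanorlabda-7,9(11)-dien-6-ol
Conditions: NaBH4, CeCl3·7H2O, MeOH, −78 °C
Reagents that add atoms: none
Why: Luche 1,2-reduction, in which hydride should attack C6 from the face opposite the axial methyl groups on C10 and C4 and so give the axial 6-alcohol cis to the C10 methyl group, as known for 6-oxo-drimanes and 6-oxo-labdanes.

Step 6
Reactants: 10 (5R,6S,10R)-12,13,14,15,16-pentanorlabda-7,9(11)-dien-6-ol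
Product: 11 (5R,6S,10R)-6-(tert-butyldimethylsilyloxy)-12,13,14,15,16-pentanorlabda-7,9(11)-diene
Conditions: TBSOTf, 2,6-lutidine, CH2Cl2, −78 °C → 0 °C
Reagents that add atoms: tert-butyldimethylsilyl triflate, CC(C)(C)[Si](C)(C)OS(=O)(=O)C(F)(F)F
Why: Silyl triflate silylation of a hindered axial allylic alcohol under non-acidic conditions that spare the diene.

Step 7
Reactants: 11 (5R,6S,10R)-6-(tert-butyldimethylsilyloxy)-12,13,14,15,16-pentanorlabda-7,9(11)-diene
Product: 13 (5R,6S,9R,10S)-6-(tert-butyldimethylsilyloxy)-12,13,14,15,16-pentanorlabd-7-en-11-ol, via B-alkyl-9-BBN adduct 12 (not isolated)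
Conditions: 9-BBN, THF, 60 °C; then NaOH, H2O2, 0 °C → rt
Reagents that add atoms: 9-borabicyclo[3.3.1]nonane, B1C2CCCC1CCC2 (boron in 12 only); hydrogen peroxide, OO (the hydroxyl oxygen of 13)
Why: Hydroboration–oxidation: 9-BBN should add to the exocyclic, less substituted alkene with boron on the terminal carbon and hydrogen on C9 from the face opposite the neighbouring angular methyl group, which makes the hydroxymethyl group equatorial and sets C9.

Step 8
Reactants: 13 (5R,6S,9R,10S)-6-(tert-butyldimethylsilyloxy)-12,13,14,15,16-pentanorlabd-7-en-11-ol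
Product: 14 (5R,6S,9R,10R)-6-(tert-butyldimethylsilyloxy)-11-[(1-phenyl-1H-tetrazol-5-yl)sulfanyl]-12,13,14,15,16-pentanorlabd-7-ene
Conditions: 1-phenyl-1H-tetrazole-5-thiol, PPh3, DIAD, THF, 0 °C → rt
Reagents that add atoms: 1-phenyl-1H-tetrazole-5-thiol, Sc1nnnn1-c1ccccc1
Why: Mitsunobu thioetherification of the primary alcohol.

Step 9
Reactants: 14 (5R,6S,9R,10R)-6-(tert-butyldimethylsilyloxy)-11-[(1-phenyl-1H-tetrazol-5-yl)sulfanyl]-12,13,14,15,16-pentanorlabd-7-ene
Product: 15 (5R,6S,9R,10R)-6-(tert-butyldimethylsilyloxy)-11-[(1-phenyl-1H-tetrazol-5-yl)sulfonyl]-12,13,14,15,16-pentanorlabd-7-ene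
Conditions: (NH4)6Mo7O24·4H2O (cat.), H2O2 (30%), EtOH, 0 °C → rt
Reagents that add atoms: hydrogen peroxide, OO
Why: Molybdate-catalysed peroxide oxidation of the sulfide to the sulfone, which should leave a trisubstituted alkene with no free allylic hydroxyl untouched.

Step 10
Reactants: 15 (5R,6S,9R,10R)-6-(tert-butyldimethylsilyloxy)-11-[(1-phenyl-1H-tetrazol-5-yl)sulfonyl]-12,13,14,15,16-pentanorlabd-7-ene
Product: 16 (5R,6S,9S,10R)-6-(tert-butyldimethylsilyloxy)-11-[(1-phenyl-1H-tetrazol-5-yl)sulfonyl]-12,13,14,15,16-pentanorlabd-7-en-17-ol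
Conditions: SeO2 (0.5 equiv), t-BuOOH, CH2Cl2, rt
Reagents that add atoms: selenium dioxide, O=[Se]=O (transfers the oxygen; re-formed by tert-butyl hydroperoxide, CC(C)(C)OO)
Why: Riley-type allylic oxidation with SeO2 and t-BuOOH (ene reaction, then [2,3]-sigmatropic shift): selenium should bind the less substituted C7 and take hydrogen from the methyl group on C8 and not from the hindered C9 methine, as known for drim-7-enes, so that the alkene stays in place.

Step 11
Reactants: 16 (5R,6S,9S,10R)-6-(tert-butyldimethylsilyloxy)-11-[(1-phenyl-1H-tetrazol-5-yl)sulfonyl]-12,13,14,15,16-pentanorlabd-7-en-17-ol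
Product: 17 (5R,6S,9S,10R)-6,17-bis(tert-butyldimethylsilyloxy)-11-[(1-phenyl-1H-tetrazol-5-yl)sulfonyl]-12,13,14,15,16-pentanorlabd-7-ene
Conditions: TBSCl, imidazole, DMF, rt
Reagents that add atoms: tert-butyldimethylsilyl chloride, CC(C)(C)[Si](C)(C)Cl
Why: Silylation of the primary allylic alcohol.

Step 12
Reactants: 18 2-methyl-2-vinyloxirane (isoprene monoepoxide, racemic); 19 4-methoxybenzyl alcohol
Product: 20 (S)-2-[(4-methoxybenzyl)oxy]-2-methylbut-3-en-1-ol
Conditions: Pd2(dba)3·CHCl3 (1 mol%), (1R,2R)-N,N′-bis[2-(diphenylphosphanyl)benzoyl]cyclohexane-1,2-diamine (3 mol%), BEt3 (1 mol%), CH2Cl2, rt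
Reagents that add atoms: none
Why: Tsuji–Trost-type dynamic kinetic asymmetric transformation: both epoxide enantiomers give interconverting π-allyl palladium complexes, the borane delivers the alcohol to the substituted terminus, and the chiral ligand sets the tertiary ether centre (later C13).

Step 13
Reactants: 20 (S)-2-[(4-methoxybenzyl)oxy]-2-methylbut-3-en-1-ol
Product: 21 (S)-2-[(4-methoxybenzyl)oxy]-2-methylbut-3-enal
Conditions: Dess–Martin periodinane, CH2Cl2, 0 °C → rt
Reagents that add atoms: none
Why: Dess–Martin oxidation of the primary alcohol; the aldehyde has no α-hydrogen and cannot epimerise.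

Step 14
Reactants: 17 (5R,6S,9S,10R)-6,17-bis(tert-butyldimethylsilyloxy)-11-[(1-phenyl-1H-tetrazol-5-yl)sulfonyl]-12,13,14,15,16-pentanorlabd-7-ene; 21 (S)-2-[(4-methoxybenzyl)oxy]-2-methylbut-3-enal
Product: 22 (5R,6S,9S,10S,13S)-6,17-bis(tert-butyldimethylsilyloxy)-13-[(4-methoxybenzyl)oxy]labda-7,11(E),14-triene
Conditions: KN(SiMe3)2, DME, −60 °C; then 21, −60 °C → rt
Reagents that add atoms: none
Why: Julia–Kocienski olefination: addition of the metalated sulfone, Smiles rearrangement and loss of SO2 and the tetrazolone should give the (E)-alkene, which α-branched partners favour, while C9 and C13 are not touched.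

Step 15
Reactants: 22 (5R,6S,9S,10S,13S)-6,17-bis(tert-butyldimethylsilyloxy)-13-[(4-methoxybenzyl)oxy]labda-7,11(E),14-triene
Product: 23 (5R,6S,9S,10S,13S)-13-[(4-methoxybenzyl)oxy]labda-7,11(E),14-triene-6,17-diol
Conditions: Bu4NF, THF, 40 °C
Reagents that add atoms: none
Why: Fluoride-induced cleavage of both silyl ethers, which the PMB ether survives.

Step 16
Reactants: 23 (5R,6S,9S,10S,13S)-13-[(4-methoxybenzyl)oxy]labda-7,11(E),14-triene-6,17-diol
Product: 24 (5R,6S,9S,10S,13S)-13-[(4-methoxybenzyl)oxy]labda-7,11(E),14-triene-6,17-diyl diacetate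
Conditions: Ac2O, pyridine, 4-(dimethylamino)pyridine (cat.), CH2Cl2, rt
Reagents that add atoms: acetic anhydride, CC(=O)OC(C)=O
Why: Acylation (nucleophilic catalysis) of the primary and the secondary alcohol; the tertiary oxygen is still protected.

Step 17
Reactants: 24 (5R,6S,9S,10S,13S)-13-[(4-methoxybenzyl)oxy]labda-7,11(E),14-triene-6,17-diyl diacetate
Product: 25 (5R,6S,9S,10S,13S)-13-hydroxylabda-7,11(E),14-triene-6,17-diyl diacetate (CNP0103498.1)
Conditions: DDQ, CH2Cl2–pH 7 phosphate buffer, 0 °C
Reagents that add atoms: none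
Why: Oxidative PMB cleavage: DDQ takes a benzylic hydride and water hydrolyses the oxocarbenium ion, under buffered conditions that should spare the allylic acetates and the tertiary bis-allylic alcohol.

**Compound list**
1 | 2,6-dimethylphenol | Cc1cccc(C)c1O | starting material
2 | 4-methoxy-2,6-dimethylphenol | COc1cc(C)c(O)c(C)c1 | intermediate
3 | 4,4-dimethoxy-2,6-dimethylcyclohexa-2,5-dien-1-one | CC1=CC(OC)(OC)C=C(C)C1=O | intermediate
4 | 5-bromo-2-methylpent-2-ene | CC(C)=CCCBr | starting material
5 | 5-(5-bromo-2-methylpentan-2-yl)-4,4-dimethoxy-2,6-dimethylcyclohex-2-en-1-one (racemic, epimer mixture) | CC1=CC(OC)(OC)C(C(C)(C)CCCBr)C(C)C1=O | intermediate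
6 | 3-(5-bromo-2-methylpentan-2-yl)-4-methoxy-2,6-dimethylphenol | Cc1cc(OC)c(C(C)(C)CCCBr)c(C)c1O | intermediate
7 | (8aR)-4-methoxy-2,5,5,8a-tetramethyl-6,7,8,8a-tetrahydronaphthalen-1(5H)-one | O=C1C(C)=CC(OC)=C2C(C)(C)CCC[C@@]12C | intermediate
8 | 9-methylidene analogue of 7 (6-methoxy trienol ether, C10 as in 7) | C=C1C(C)=CC(OC)=C2C(C)(C)CCC[C@@]12C | intermediate
9 | (5R,10R)-12,13,14,15,16-pentanorlabda-7,9(11)-dien-6-one | C=C1C(C)=CC(=O)[C@@H]2C(C)(C)CCC[C@@]12C | intermediate
10 | (5R,6S,10R)-12,13,14,15,16-pentanorlabda-7,9(11)-dien-6-ol | C=C1C(C)=C[C@H](O)[C@@H]2C(C)(C)CCC[C@@]12C | intermediate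
11 | (5R,6S,10R)-6-(tert-butyldimethylsilyloxy)-12,13,14,15,16-pentanorlabda-7,9(11)-diene | C=C1C(C)=C[C@H](O[Si](C)(C)C(C)(C)C)[C@@H]2C(C)(C)CCC[C@@]12C | intermediate
12 | 9-[6-(tert-butyldimethylsilyloxy)-12,13,14,15,16-pentanorlabd-7-en-11-yl]-9-borabicyclo[3.3.1]nonane (C5, C6, C9, C10 as in 13) | C(B1C2CCCC1CCC2)[C@@H]1C(C)=C[C@H](O[Si](C)(C)C(C)(C)C)[C@@H]2C(C)(C)CCC[C@@]12C | intermediate
13 | (5R,6S,9R,10S)-6-(tert-butyldimethylsilyloxy)-12,13,14,15,16-pentanorlabd-7-en-11-ol | OC[C@@H]1C(C)=C[C@H](O[Si](C)(C)C(C)(C)C)[C@@H]2C(C)(C)CCC[C@@]12C | intermediate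
14 | (5R,6S,9R,10R)-6-(tert-butyldimethylsilyloxy)-11-[(1-phenyl-1H-tetrazol-5-yl)sulfanyl]-12,13,14,15,16-pentanorlabd-7-ene | C(Sc3nnnn3-c3ccccc3)[C@@H]1C(C)=C[C@H](O[Si](C)(C)C(C)(C)C)[C@@H]2C(C)(C)CCC[C@@]12C | intermediate
15 | (5R,6S,9R,10R)-6-(tert-butyldimethylsilyloxy)-11-[(1-phenyl-1H-tetrazol-5-yl)sulfonyl]-12,13,14,15,16-pentanorlabd-7-ene | C(S(=O)(=O)c3nnnn3-c3ccccc3)[C@@H]1C(C)=C[C@H](O[Si](C)(C)C(C)(C)C)[C@@H]2C(C)(C)CCC[C@@]12C | intermediate
16 | (5R,6S,9S,10R)-6-(tert-butyldimethylsilyloxy)-11-[(1-phenyl-1H-tetrazol-5-yl)sulfonyl]-12,13,14,15,16-pentanorlabd-7-en-17-ol | C(S(=O)(=O)c3nnnn3-c3ccccc3)[C@@H]1C(CO)=C[C@H](O[Si](C)(C)C(C)(C)C)[C@@H]2C(C)(C)CCC[C@@]12C | intermediate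
17 | (5R,6S,9S,10R)-6,17-bis(tert-butyldimethylsilyloxy)-11-[(1-phenyl-1H-tetrazol-5-yl)sulfonyl]-12,13,14,15,16-pentanorlabd-7-ene | C(S(=O)(=O)c3nnnn3-c3ccccc3)[C@@H]1C(CO[Si](C)(C)C(C)(C)C)=C[C@H](O[Si](C)(C)C(C)(C)C)[C@@H]2C(C)(C)CCC[C@@]12C | intermediate
18 | 2-methyl-2-vinyloxirane (racemic) | C=CC1(C)CO1 | starting material
19 | 4-methoxybenzyl alcohol | COc1ccc(CO)cc1 | starting material
20 | (S)-2-[(4-methoxybenzyl)oxy]-2-methylbut-3-en-1-ol | C=C[C@](C)(OCc1ccc(OC)cc1)CO | intermediate
21 | (S)-2-[(4-methoxybenzyl)oxy]-2-methylbut-3-enal | C=C[C@](C)(OCc1ccc(OC)cc1)C=O | intermediate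
22 | (5R,6S,9S,10S,13S)-6,17-bis(tert-butyldimethylsilyloxy)-13-[(4-methoxybenzyl)oxy]labda-7,11(E),14-triene | C=C[C@](C)(OCc3ccc(OC)cc3)/C=C/[C@@H]1C(CO[Si](C)(C)C(C)(C)C)=C[C@H](O[Si](C)(C)C(C)(C)C)[C@@H]2C(C)(C)CCC[C@@]12C | intermediate
23 | (5R,6S,9S,10S,13S)-13-[(4-methoxybenzyl)oxy]labda-7,11(E),14-triene-6,17-diol | C=C[C@](C)(OCc3ccc(OC)cc3)/C=C/[C@@H]1C(CO)=C[C@H](O)[C@@H]2C(C)(C)CCC[C@@]12C | intermediate
24 | (5R,6S,9S,10S,13S)-13-[(4-methoxybenzyl)oxy]labda-7,11(E),14-triene-6,17-diyl diacetate | C=C[C@](C)(OCc3ccc(OC)cc3)/C=C/[C@@H]1C(COC(C)=O)=C[C@H](OC(C)=O)[C@@H]2C(C)(C)CCC[C@@]12C | intermediate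
25 | (5R,6S,9S,10S,13S)-13-hydroxylabda-7,11(E),14-triene-6,17-diyl diacetate | C=C[C@](C)(O)/C=C/[C@@H]1C(COC(C)=O)=C[C@H](OC(C)=O)[C@@H]2C(C)(C)CCC[C@@]12C | target

**Step count**
Total: 17 steps. Longest linear sequence: 15 steps (steps 1–11 and 14–17, from 2,6-dimethylphenol); steps 12–13 make the side-chain aldehyde.

**Steps most likely to fail, with fallbacks**

Step 3 (bears the label). What may go wrong: weak facial discrimination inside the phenoxide–ammonium ion pair, so that the enantiomeric excess is low, or intermolecular O-alkylation outrunning the ring closure. The fallback uses known chemistry and replaces the catalyst by an auxiliary on the C6 oxygen; it sets out from 3 and comes back at 9. Transketalisation of 3 with (R,R)-hydrobenzoin (pyridinium p-toluenesulfonate, benzene, reflux) should give the chiral spiroketal F1. The same iron-hydride radical addition of 4 as in step 2, without the acid treatment, should give the conjugate adduct F2; the C2-symmetric ketal directs the radical to one face of the β-carbon, the diastereomers can be separated, and the hydrobenzoin antipode is chosen to give the C5 configuration drawn. KOtBu in THF then closes ring A by C-alkylation of the C9 ketone enolate at C10 (6-exo-tet), cis to the tether because allylic 1,2-strain holds it pseudoaxial, giving the cis-fused keto ketal F3. Methylenation with Cp2TiMe2 gives the methylidene ketal F4, and aqueous HCl in THF removes the auxiliary and epimerises C5 through the C6 enol to the trans-fused ketone 9.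

Step 2. What may go wrong: the iron hydride reduces the electron-poor dienone (with loss of methoxide, back to phenol 2) faster than it transfers hydrogen to the alkene, or the tertiary radical adds too slowly next to the ketal carbon. The fallback generates the same radical without a metal hydride; it sets out from 3 and comes back at 6. The dianion of isobutyric acid (LDA) is alkylated with 1,3-dibromopropane to 5-bromo-2,2-dimethylpentanoic acid F5, which is converted into its N-hydroxyphthalimide ester F6 (N-hydroxyphthalimide, DIC). Visible-light reductive decarboxylation of F6 (Ru(bpy)3(PF6)2, Hantzsch ester, i-Pr2NEt, CH2Cl2, blue light) in the presence of 3 should give adduct 5, and TsOH·H2O then gives 6.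

Step 10. What may go wrong: hydrogen abstraction at the C9 methine instead of the methyl group, over-oxidation to the enal, or a slow ene reaction next to the silyl ether. The fallback brings in the oxygen through an epoxide; it sets out from 15 and comes back at 16. Epoxidation with mCPBA/NaHCO3 from the face opposite the 6-silyloxy and C10 methyl groups should give the 7,8-epoxide F7. TMSOTf and DBU open it at the tertiary C8 with loss of a methyl proton to the exocyclic allylic trimethylsilyl ether F8, and K2CO3 in MeOH gives the allylic alcohol F9. A catalytic 1,3-transposition with Ph3SiOReO3 then moves the hydroxyl group to C17 and the alkene back into the ring (more substituted alkene, primary alcohol), giving 16.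

**Further compounds**
F1 | step 3 | (2R,3R)-7,9-dimethyl-2,3-diphenyl-1,4-dioxaspiro[4.5]deca-6,9-dien-8-one | CC1=CC2(O[C@H](c3ccccc3)[C@@H](c3ccccc3)O2)C=C(C)C1=O
F2 | step 3 | conjugate adduct of F1 with the 5-bromo-2-methylpentan-2-yl radical (C10 epimer mixture) | CC1=CC2(O[C@H](c3ccccc3)[C@@H](c3ccccc3)O2)[C@@H](C(C)(C)CCCBr)C(C)C1=O
F3 | step 3 | cis-fused 6-[(R,R)-hydrobenzoin ketal] of 4,4,8,10-tetramethyldecal-7-ene-6,9-dione (5-epi, C10 as in 9) | O=C1C(C)=CC3(O[C@H](c4ccccc4)[C@@H](c4ccccc4)O3)[C@H]2C(C)(C)CCC[C@@]12C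
F4 | step 3 | 9-methylidene analogue of F3 | C=C1C(C)=CC3(O[C@H](c4ccccc4)[C@@H](c4ccccc4)O3)[C@H]2C(C)(C)CCC[C@@]12C
F5 | step 2 | 5-bromo-2,2-dimethylpentanoic acid | OC(=O)C(C)(C)CCCBr
F6 | step 2 | 1,3-dioxoisoindolin-2-yl 5-bromo-2,2-dimethylpentanoate | O=C(ON1C(=O)c2ccccc2C1=O)C(C)(C)CCCBr
F7 | step 10 | 7,8-epoxide of 15 (oxygen on the face opposite the 6-silyloxy group) | C(S(=O)(=O)c4nnnn4-c4ccccc4)[C@@H]1[C@@]3(C)O[C@H]3[C@H](O[Si](C)(C)C(C)(C)C)[C@@H]2C(C)(C)CCC[C@@]12C
F8 | step 10 | 7-(trimethylsilyloxy)-8(17)-methylidene isomer derived from F7 | C(S(=O)(=O)c4nnnn4-c4ccccc4)[C@@H]1C(=C)[C@@H](O[Si](C)(C)C)[C@H](O[Si](C)(C)C(C)(C)C)[C@@H]2C(C)(C)CCC[C@@]12C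
F9 | step 10 | 7-hydroxy-8(17)-methylidene isomer of 16 | C(S(=O)(=O)c4nnnn4-c4ccccc4)[C@@H]1C(=C)[C@@H](O)[C@H](O[Si](C)(C)C(C)(C)C)[C@@H]2C(C)(C)CCC[C@@]12C
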